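**Retrosynthetic overview**

1. Target (ring A = tetrahydropyridine N1, C2, C3=C4, C5, C6; ring B = 13-membered lactam through N1 and C6): the last operations are Boc removal from N5 and formation of the pentyl ketone by propyl cuprate addition to a vinyl ketone, itself oxidised from a vinyl carbinol.
2. Ring B: amide bond N10–C11 by macrolactamisation, after N1 has been alkylated (reductive amination) with a three-carbon aldehyde that carries the N-Boc-4-azidobutyl unit.
3. Ring A: ring-rearrangement metathesis. The feature used: C2, C3 and the first three carbons of the oxoheptyl arm (CH2, carbonyl carbon, next CH2) are the five carbons of a cis-4-aminocyclopent-2-en-1-ol, with N1 on the carbon that becomes C2 and the future ketone oxygen on the carbinol carbon; C4, C5, C6 and the acetamide arm are an N-homoallyl group from (R)-3-aminohex-5-enoic acid.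
4. Metathesis precursor: palladium-catalysed allylic amination of the silylated (1R,4S)-monoacetate of cis-cyclopent-2-ene-1,4-diol with the amino ester (net retention), so that C2 and C6 both come from enantiopure building blocks.
5. Order of ring formation: ring A (step 4), then ring B (step 10).

Key step: step 4

Assumption: the descriptors of the target SMILES are read as absolute configuration, (13R,17S) in bicyclo[11.4.0] numbering; the small ring is numbered N1, C2 (oxoheptyl arm), C3=C4, C5, C6 (acetamide arm) throughout, and 4-azidobutan-1-amine is taken as a purchasable, putrescine-derived reagent.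

**Route**

Step 1
Reactants: 1 (3R)-3-aminohex-5-enoic acid
Product: 2 methyl (3R)-3-aminohex-5-enoate hydrochloride
Conditions: SOCl2, MeOH, 0 °C to reflux
Reagents that add atoms: methanol CO; thionyl chloride O=S(Cl)Cl (source of the chloride of the salt)
Why: Fischer-type esterification by HCl generated in situ should give the ester salt, and the β-stereocentre carries no hydrogen that is acidic under these conditions.

Step 2
Reactants: 3 (1R,4S)-cis-4-acetoxycyclopent-2-en-1-ol
Product: 4 (1S,4R)-cis-4-(tert-butyldimethylsilyloxy)cyclopent-2-en-1-yl acetate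
Conditions: TBSCl, imidazole, DMF, rt
Reagents that add atoms: tert-butyldimethylsilyl chloride CC(C)(C)[Si](C)(C)Cl
Why: Imidazole-promoted silylation of the free secondary alcohol should leave the acetate untouched and both stereocentres unchanged.

Step 3
Reactants: 4 (1S,4R)-cis-4-(tert-butyldimethylsilyloxy)cyclopent-2-en-1-yl acetate; 2 methyl (3R)-3-aminohex-5-enoate hydrochloride
Product: 6 methyl (3R)-3-{[(1S,4R)-4-(tert-butyldimethylsilyloxy)cyclopent-2-en-1-yl]amino}hex-5-enoate, via methyl (3R)-3-aminohex-5-enoate 5 (not isolated)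
Conditions: Pd(PPh3)4 (5 mol %), Et3N (2.2 equiv), THF, 50 °C
Reagents that add atoms: none
Why: Tsuji–Trost allylic amination, in which zerovalent palladium ionises the acetate with inversion on the face opposite both oxygen substituents and the amine (freed by Et3N) attacks the allyl terminus remote from the silyloxy group anti to palladium, so double inversion should give the cis-1,4 amine with net retention; the unsymmetrical allyl complex cannot racemise.

Step 4
Reactants: 6 methyl (3R)-3-{[(1S,4R)-4-(tert-butyldimethylsilyloxy)cyclopent-2-en-1-yl]amino}hex-5-enoate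
Product: 9 methyl {(2S,6R)-2-[(2R)-2-(tert-butyldimethylsilyloxy)but-3-en-1-yl]-1,2,5,6-tetrahydropyridin-6-yl}acetate (trans-2,6), via ammonium tosylate of the diene 7 (not isolated), via ammonium tosylate of the tetrahydropyridine 8 (not isolated)
Conditions: TsOH·H2O (1.0 equiv), CH2Cl2, rt; then RuCl2(=CHPh)(PCy3)(H2IMes) (second-generation Grubbs catalyst, 5 mol %), ethylene (1 atm), 40 °C; aq NaHCO3 work-up
Reagents that add atoms: ethylene C=C (methylidene exchange: it supplies the terminal CH2 of the new vinyl group while the terminal CH2 of the hexenoate arm leaves as ethylene; net isomerisation)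
Why: The ruthenium alkylidene should load on the unhindered terminal alkene of the hexenoate arm, add [2+2] across the cyclopentene double bond and, by cycloreversion of the metallacyclobutane, open the carbocycle while forming the C3=C4 bond, after which ethylene caps the new alkylidene as the vinyl group. This is a ring-rearrangement (ring-opening/ring-closing) metathesis, of the known class that converts N-alkenyl cycloalk-2-enylamines into 2-substituted tetrahydropyridines, run on the ammonium salt as is usual for metathesis of basic amines. Ring A closes by ring-closing metathesis in which the alkylidene carbon C4 joins the former cyclopentene carbon C3, a six-membered closure. No stereocentre is created: C2 is the former nitrogen-bearing cyclopentene carbon, C6 the amino acid carbon and the carbinol the former silyloxy carbon, and none of their bonds changes, so the trans-2,6 relation follows from the two building blocks. The step needs closure onto the alkene carbon next to nitrogen (six-membered ring) and not the distal one (eight-membered ring), which ring size secures. It also needs an equilibrium on the side of the azacycle, which release of cyclopentene strain into an unstrained ring provides, while ethylene suppresses oligomers and protonation keeps the nitrogen lone pair off ruthenium.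

Step 5
Reactants: 10 4-azidobutan-1-amine; 11 methyl acrylate
Product: 13 methyl 3-[(4-azidobutyl)(tert-butoxycarbonyl)amino]propanoate, via methyl 3-[(4-azidobutyl)amino]propanoate 12 (not isolated)
Conditions: MeOH, 0 °C to rt (amine in slight excess); then Boc2O, rt
Reagents that add atoms: di-tert-butyl dicarbonate CC(C)(C)OC(=O)OC(=O)OC(C)(C)C
Why: Aza-Michael addition of the primary amine to the acrylate should stop at the mono-adduct with a slight excess of amine, and the secondary amine is then capped as its carbamate in the same flask.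

Step 6
Reactants: 13 methyl 3-[(4-azidobutyl)(tert-butoxycarbonyl)amino]propanoate
Product: 14 tert-butyl (4-azidobutyl)(3-hydroxypropyl)carbamate
Conditions: LiBH4, THF, 0 °C to rt
Reagents that add atoms: none
Why: Hydride reduction of the methyl ester with LiBH4 should give the primary alcohol, alkyl azide and carbamate being inert to this reagent at room temperature.

Step 7
Reactants: 14 tert-butyl (4-azidobutyl)(3-hydroxypropyl)carbamate
Product: 15 tert-butyl (4-azidobutyl)(3-oxopropyl)carbamate
Conditions: Dess–Martin periodinane, CH2Cl2, rt; used promptly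
Reagents that add atoms: none
Why: Dess–Martin oxidation stops at the aldehyde under near-neutral conditions, and the fully substituted carbamate nitrogen is a poor leaving group for β-elimination.

Step 8
Reactants: 9 methyl {(2S,6R)-2-[(2R)-2-(tert-butyldimethylsilyloxy)but-3-en-1-yl]-1,2,5,6-tetrahydropyridin-6-yl}acetate; 15 tert-butyl (4-azidobutyl)(3-oxopropyl)carbamate
Product: 17 methyl {(2S,6R)-1-{3-[(4-azidobutyl)(tert-butoxycarbonyl)amino]propyl}-2-[(2R)-2-(tert-butyldimethylsilyloxy)but-3-en-1-yl]-1,2,5,6-tetrahydropyridin-6-yl}acetate, via iminium acetate 16 (not isolated)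
Conditions: NaBH(OAc)3, AcOH, ClCH2CH2Cl, rt
Reagents that add atoms: none
Why: Reductive amination, in which the unhindered aldehyde condenses with the ring amine to an iminium ion that NaBH(OAc)3 reduces faster than the aldehyde, should alkylate N1 while ester, azide, silyl ether and both alkenes are inert and C2 and C6 are untouched.

Step 9
Reactants: 17 methyl {(2S,6R)-1-{3-[(4-azidobutyl)(tert-butoxycarbonyl)amino]propyl}-2-[(2R)-2-(tert-butyldimethylsilyloxy)but-3-en-1-yl]-1,2,5,6-tetrahydropyridin-6-yl}acetate
Product: 19 {(2S,6R)-1-{3-[(4-azidobutyl)(tert-butoxycarbonyl)amino]propyl}-2-[(2R)-2-(tert-butyldimethylsilyloxy)but-3-en-1-yl]-1,2,5,6-tetrahydropyridin-6-yl}acetic acid, via lithium carboxylate 18 (not isolated)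
Conditions: LiOH·H2O, THF/MeOH/H2O, 0 °C to rt; 1 M HCl to pH 6, extraction
Reagents that add atoms: lithium hydroxide [Li+].[OH-] (its oxygen becomes the carboxyl OH)
Why: Saponification of the methyl ester under mild conditions should spare the secondary silyl ether, carbamate and azide, and the β-amino ester does not eliminate at this temperature, so C6 is preserved.

Step 10
Reactants: 19 {(2S,6R)-1-{3-[(4-azidobutyl)(tert-butoxycarbonyl)amino]propyl}-2-[(2R)-2-(tert-butyldimethylsilyloxy)but-3-en-1-yl]-1,2,5,6-tetrahydropyridin-6-yl}acetic acid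
Product: 23 tert-butyl (13R,17S)-17-[(2R)-2-(tert-butyldimethylsilyloxy)but-3-en-1-yl]-11-oxo-1,5,10-triazabicyclo[11.4.0]heptadec-15-ene-5-carboxylate, via iminophosphorane 20 (not isolated), via amino acid 21 (not isolated), via pentafluorophenyl ester 22 (not isolated)
Conditions: PMe3, THF/H2O, rt; concentrate, toluene azeotrope; then slow addition to pentafluorophenyl diphenylphosphinate, i-Pr2NEt, MeCN (final 1 mM), rt
Reagents that add atoms: none
Why: Staudinger reduction should unmask the primary amine, and the phosphinate reagent then activates the carboxylate as its pentafluorophenyl ester, which the amine attacks under high dilution to close the 13-membered ring B (macrolactamisation); the tertiary amine and the carbamate nitrogen cannot be acylated.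

Step 11
Reactants: 23 tert-butyl (13R,17S)-17-[(2R)-2-(tert-butyldimethylsilyloxy)but-3-en-1-yl]-11-oxo-1,5,10-triazabicyclo[11.4.0]heptadec-15-ene-5-carboxylate
Product: 24 tert-butyl (13R,17S)-17-[(2R)-2-hydroxybut-3-en-1-yl]-11-oxo-1,5,10-triazabicyclo[11.4.0]heptadec-15-ene-5-carboxylate
Conditions: Bu4NF, THF, 0 °C to rt
Reagents that add atoms: none
Why: Fluoride-induced desilylation should free the allylic alcohol, with carbamate, lactam and alkenes stable to the reagent.

Step 12
Reactants: 24 tert-butyl (13R,17S)-17-[(2R)-2-hydroxybut-3-en-1-yl]-11-oxo-1,5,10-triazabicyclo[11.4.0]heptadec-15-ene-5-carboxylate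
Product: 25 tert-butyl (13R,17S)-11-oxo-17-(2-oxobut-3-en-1-yl)-1,5,10-triazabicyclo[11.4.0]heptadec-15-ene-5-carboxylate
Conditions: Dess–Martin periodinane, NaHCO3, CH2Cl2, 0 °C; filtered cold and used at once
Reagents that add atoms: none
Why: Dess–Martin oxidation of the secondary allylic alcohol under buffered, non-basic conditions at low temperature should give the vinyl ketone without retro-Michael loss of N1 from the β-amino ketone; the carbinol stereocentre is removed on purpose.

Step 13
Reactants: 25 tert-butyl (13R,17S)-11-oxo-17-(2-oxobut-3-en-1-yl)-1,5,10-triazabicyclo[11.4.0]heptadec-15-ene-5-carboxylate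
Product: 27 tert-butyl (13R,17S)-11-oxo-17-(2-oxoheptyl)-1,5,10-triazabicyclo[11.4.0]heptadec-15-ene-5-carboxylate, via bromomagnesium enolate 26 (not isolated)
Conditions: n-PrMgBr (6 equiv), CuBr·SMe2 (3 equiv), THF, −40 °C; then 25, −78 °C; aq NH4Cl/NH3
Reagents that add atoms: n-propylmagnesium bromide CCC[Mg]Br
Why: Conjugate addition of the Gilman-type magnesium dipropylcuprate to the unhindered vinyl ketone is far faster than attack on lactam or carbamate at −78 °C (the excess allows for the lactam N–H), and the enolate forms on the side remote from C2, so neither elimination of N1 nor epimerisation at C2 is expected before the mild protonation.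

Step 14
Reactants: 27 tert-butyl (13R,17S)-11-oxo-17-(2-oxoheptyl)-1,5,10-triazabicyclo[11.4.0]heptadec-15-ene-5-carboxylate
Product: 29 (13R,17S)-17-(2-oxoheptyl)-1,5,10-triazabicyclo[11.4.0]heptadec-15-en-11-one (CNP0183222.1), via bis(trifluoroacetate) salt 28 (not isolated)
Conditions: CF3CO2H, CH2Cl2, 0 °C; cold aq NaHCO3, extraction
Reagents that add atoms: none
Why: Acidolysis of the tert-butyl carbamate (loss of isobutene and CO2) proceeds with both amines protonated, which disfavours enolisation toward C2, and cold bicarbonate neutralisation should release the free base without retro-Michael epimerisation.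

**Compound list**

1 | (3R)-3-aminohex-5-enoic acid | N[C@H](CC=C)CC(=O)O | starting material
2 | methyl (3R)-3-aminohex-5-enoate hydrochloride | Cl.N[C@H](CC=C)CC(=O)OC | intermediate
3 | (1R,4S)-cis-4-acetoxycyclopent-2-en-1-ol | C1[C@H](OC(C)=O)C=C[C@@H]1O | starting material
4 | (1S,4R)-cis-4-(tert-butyldimethylsilyloxy)cyclopent-2-en-1-yl acetate | C1[C@H](OC(C)=O)C=C[C@@H]1O[Si](C)(C)C(C)(C)C | intermediate
5 | methyl (3R)-3-aminohex-5-enoate (free base) | N[C@H](CC=C)CC(=O)OC | intermediate
6 | methyl (3R)-3-{[(1S,4R)-4-(tert-butyldimethylsilyloxy)cyclopent-2-en-1-yl]amino}hex-5-enoate | C1[C@H](N[C@H](CC=C)CC(=O)OC)C=C[C@@H]1O[Si](C)(C)C(C)(C)C | intermediate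
7 | 4-methylbenzenesulfonate salt of 6 | C1[C@H]([NH2+][C@H](CC=C)CC(=O)OC)C=C[C@@H]1O[Si](C)(C)C(C)(C)C.Cc1ccc(cc1)S(=O)(=O)[O-] | intermediate
8 | 4-methylbenzenesulfonate salt of 9 | C=C[C@H](O[Si](C)(C)C(C)(C)C)C[C@H]1C=CC[C@H](CC(=O)OC)[NH2+]1.Cc1ccc(cc1)S(=O)(=O)[O-] | intermediate
9 | methyl {(2S,6R)-2-[(2R)-2-(tert-butyldimethylsilyloxy)but-3-en-1-yl]-1,2,5,6-tetrahydropyridin-6-yl}acetate | C=C[C@H](O[Si](C)(C)C(C)(C)C)C[C@H]1C=CC[C@H](CC(=O)OC)N1 | intermediate
10 | 4-azidobutan-1-amine | NCCCCN=[N+]=[N-] | starting material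
11 | methyl acrylate | C=CC(=O)OC | starting material
12 | methyl 3-[(4-azidobutyl)amino]propanoate | COC(=O)CCNCCCCN=[N+]=[N-] | intermediate
13 | methyl 3-[(4-azidobutyl)(tert-butoxycarbonyl)amino]propanoate | COC(=O)CCN(CCCCN=[N+]=[N-])C(=O)OC(C)(C)C | intermediate
14 | tert-butyl (4-azidobutyl)(3-hydroxypropyl)carbamate | OCCCN(CCCCN=[N+]=[N-])C(=O)OC(C)(C)C | intermediate
15 | tert-butyl (4-azidobutyl)(3-oxopropyl)carbamate | O=CCCN(CCCCN=[N+]=[N-])C(=O)OC(C)(C)C | intermediate
16 | iminium acetate formed from 9 and 15 (N1=CH of the propyl arm) | C=C[C@H](O[Si](C)(C)C(C)(C)C)C[C@H]1C=CC[C@H](CC(=O)OC)[N+]1=CCCN(CCCCN=[N+]=[N-])C(=O)OC(C)(C)C.CC(=O)[O-] | intermediate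
17 | methyl {(2S,6R)-1-{3-[(4-azidobutyl)(tert-butoxycarbonyl)amino]propyl}-2-[(2R)-2-(tert-butyldimethylsilyloxy)but-3-en-1-yl]-1,2,5,6-tetrahydropyridin-6-yl}acetate | C=C[C@H](O[Si](C)(C)C(C)(C)C)C[C@H]1C=CC[C@H](CC(=O)OC)N1CCCN(CCCCN=[N+]=[N-])C(=O)OC(C)(C)C | intermediate
18 | lithium salt of acid 19 | C=C[C@H](O[Si](C)(C)C(C)(C)C)C[C@H]1C=CC[C@H](CC(=O)[O-])N1CCCN(CCCCN=[N+]=[N-])C(=O)OC(C)(C)C.[Li+] | intermediate
19 | {(2S,6R)-1-{3-[(4-azidobutyl)(tert-butoxycarbonyl)amino]propyl}-2-[(2R)-2-(tert-butyldimethylsilyloxy)but-3-en-1-yl]-1,2,5,6-tetrahydropyridin-6-yl}acetic acid | C=C[C@H](O[Si](C)(C)C(C)(C)C)C[C@H]1C=CC[C@H](CC(=O)O)N1CCCN(CCCCN=[N+]=[N-])C(=O)OC(C)(C)C | intermediate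
20 | trimethyliminophosphorane of 19 (N=PMe3 in place of the azide) | C=C[C@H](O[Si](C)(C)C(C)(C)C)C[C@H]1C=CC[C@H](CC(=O)O)N1CCCN(CCCCN=P(C)(C)C)C(=O)OC(C)(C)C | intermediate
21 | amino acid (primary amine in place of the azide of 19) | C=C[C@H](O[Si](C)(C)C(C)(C)C)C[C@H]1C=CC[C@H](CC(=O)O)N1CCCN(CCCCN)C(=O)OC(C)(C)C | intermediate
22 | pentafluorophenyl ester of amino acid 21 | C=C[C@H](O[Si](C)(C)C(C)(C)C)C[C@H]1C=CC[C@H](CC(=O)Oc2c(F)c(F)c(F)c(F)c2F)N1CCCN(CCCCN)C(=O)OC(C)(C)C | intermediate
23 | tert-butyl (13R,17S)-17-[(2R)-2-(tert-butyldimethylsilyloxy)but-3-en-1-yl]-11-oxo-1,5,10-triazabicyclo[11.4.0]heptadec-15-ene-5-carboxylate | C=C[C@H](O[Si](C)(C)C(C)(C)C)C[C@H]1C=CC[C@@H]2CC(=O)NCCCCN(C(=O)OC(C)(C)C)CCCN21 | intermediate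
24 | tert-butyl (13R,17S)-17-[(2R)-2-hydroxybut-3-en-1-yl]-11-oxo-1,5,10-triazabicyclo[11.4.0]heptadec-15-ene-5-carboxylate | C=C[C@H](O)C[C@H]1C=CC[C@@H]2CC(=O)NCCCCN(C(=O)OC(C)(C)C)CCCN21 | intermediate
25 | tert-butyl (13R,17S)-11-oxo-17-(2-oxobut-3-en-1-yl)-1,5,10-triazabicyclo[11.4.0]heptadec-15-ene-5-carboxylate | C=CC(=O)C[C@H]1C=CC[C@@H]2CC(=O)NCCCCN(C(=O)OC(C)(C)C)CCCN21 | intermediate
26 | bromomagnesium enolate of 27 (C2'=C3' enolate of the heptanone arm) | CCCCC=C(O[Mg]Br)C[C@H]1C=CC[C@@H]2CC(=O)NCCCCN(C(=O)OC(C)(C)C)CCCN21 | intermediate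
27 | tert-butyl (13R,17S)-11-oxo-17-(2-oxoheptyl)-1,5,10-triazabicyclo[11.4.0]heptadec-15-ene-5-carboxylate | CCCCCC(=O)C[C@H]1C=CC[C@@H]2CC(=O)NCCCCN(C(=O)OC(C)(C)C)CCCN21 | intermediate
28 | bis(trifluoroacetate) salt of 29 | CCCCCC(=O)C[C@H]1C=CC[C@@H]2CC(=O)NCCCC[NH2+]CCC[NH+]21.[O-]C(=O)C(F)(F)F.[O-]C(=O)C(F)(F)F | intermediate
29 | (13R,17S)-17-(2-oxoheptyl)-1,5,10-triazabicyclo[11.4.0]heptadec-15-en-11-one (CNP0183222.1) | CCCCCC(=O)C[C@H]1C=CC[C@@H]2CC(=O)NCCCCNCCCN21 | target

**Step count and risks**

Total step count: 14.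
Longest linear sequence: 10 steps (step 1 or 2, then 3, 4 and 8–14; the arm sequence 5–7 followed by 8–14 is equally long).

Steps most likely to fail:

1. Step 4. The catalyst may be deactivated by nitrogen that is not fully protonated, the rearrangement may stall at ring-opened oligomers, or the silyl ether may be partly lost under the acidic medium. Fallback: the nitrogen is carried through the metathesis as a neutral amide. Setting out from 6, acylation with trifluoroacetic anhydride (Et3N, CH2Cl2, 0 °C) should give methyl (3R)-3-{[(1S,4R)-4-(tert-butyldimethylsilyloxy)cyclopent-2-en-1-yl](trifluoroacetyl)amino}hex-5-enoate F1. Ring-rearrangement metathesis of this amide without acid (RuCl2(=CHPh)(PCy3)(H2IMes), ethylene, CH2Cl2, 40 °C) should give methyl {(2S,6R)-2-[(2R)-2-(tert-butyldimethylsilyloxy)but-3-en-1-yl]-1-(trifluoroacetyl)-1,2,5,6-tetrahydropyridin-6-yl}acetate F2. Methanolysis of the trifluoroacetamide (K2CO3, MeOH, rt) then comes back to the route at 9.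

2. Step 12 (with its follow-up, step 13). The vinyl ketone may polymerise, or N1 may be expelled by retro-Michael reaction with loss of configuration at C2, before the cuprate is added. Fallback: the vinyl ketone is avoided. Setting out from 24, cross-metathesis of the vinyl carbinol with excess 1-pentene (RuCl2(=CH-2-(i-PrO)C6H4)(H2IMes), CH2Cl2, 40 °C; the hindered tertiary N1 binds ruthenium poorly) should give tert-butyl (13R,17S)-17-[(2R,3E)-2-hydroxyhept-3-en-1-yl]-11-oxo-1,5,10-triazabicyclo[11.4.0]heptadec-15-ene-5-carboxylate F3. Dess–Martin oxidation should give the β-propyl enone tert-butyl (13R,17S)-11-oxo-17-[(3E)-2-oxohept-3-en-1-yl]-1,5,10-triazabicyclo[11.4.0]heptadec-15-ene-5-carboxylate F4, which has no terminal vinyl group to polymerise. Conjugate reduction with [CuH(PPh3)]6 in wet toluene, which leaves the isolated ring alkene alone, comes back to the route at 27.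

3. Step 8. Iminium formation at the doubly α-branched N1 may be slow, so that reduction of the aldehyde back to the alcohol and aldol self-condensation consume the arm. Fallback: the bond is made by direct displacement instead of through an iminium ion. Setting out from 14, mesylation (MsCl, Et3N, CH2Cl2, 0 °C) should give 3-[(4-azidobutyl)(tert-butoxycarbonyl)amino]propyl methanesulfonate F5. Halide exchange (NaI, acetone, rt) should give tert-butyl (4-azidobutyl)(3-iodopropyl)carbamate F6. Alkylation of amine 9 with this primary iodide (K2CO3, MeCN, 60 °C) comes back to the route at 17.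

**Further compounds**

F1 | step 4 | methyl (3R)-3-{[(1S,4R)-4-(tert-butyldimethylsilyloxy)cyclopent-2-en-1-yl](trifluoroacetyl)amino}hex-5-enoate | C1[C@H](N(C(=O)C(F)(F)F)[C@H](CC=C)CC(=O)OC)C=C[C@@H]1O[Si](C)(C)C(C)(C)C
F2 | step 4 | methyl {(2S,6R)-2-[(2R)-2-(tert-butyldimethylsilyloxy)but-3-en-1-yl]-1-(trifluoroacetyl)-1,2,5,6-tetrahydropyridin-6-yl}acetate | C=C[C@H](O[Si](C)(C)C(C)(C)C)C[C@H]1C=CC[C@H](CC(=O)OC)N1C(=O)C(F)(F)F
F3 | step 12 | tert-butyl (13R,17S)-17-[(2R,3E)-2-hydroxyhept-3-en-1-yl]-11-oxo-1,5,10-triazabicyclo[11.4.0]heptadec-15-ene-5-carboxylate | CCC/C=C/[C@H](O)C[C@H]1C=CC[C@@H]2CC(=O)NCCCCN(C(=O)OC(C)(C)C)CCCN21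
F4 | step 12 | tert-butyl (13R,17S)-11-oxo-17-[(3E)-2-oxohept-3-en-1-yl]-1,5,10-triazabicyclo[11.4.0]heptadec-15-ene-5-carboxylate | CCC/C=C/C(=O)C[C@H]1C=CC[C@@H]2CC(=O)NCCCCN(C(=O)OC(C)(C)C)CCCN21
F5 | step 8 | 3-[(4-azidobutyl)(tert-butoxycarbonyl)amino]propyl methanesulfonate | CS(=O)(=O)OCCCN(CCCCN=[N+]=[N-])C(=O)OC(C)(C)C
F6 | step 8 | tert-butyl (4-azidobutyl)(3-iodopropyl)carbamate | ICCCN(CCCCN=[N+]=[N-])C(=O)OC(C)(C)C
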